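**Plan**

1. Numbering: ring C1 (bears the chain), C2 (bears CH3), C3, C4, C5, C6 (CMe2); chain C1′ (on C1) to C9′ (on the arene). Cuts, in retrosynthetic order: the two O–CH3 masks, ring bond C3–C4, diene bond C1–C2 (to an isopropenyl boronate), chain bond C1′–C2′ (enolate alkylation), arene–C9′ (aryllithium plus geranyl bromide).
2. Enabling feature: the tetrasubstituted C1=C2 bond lies between the allylic C3 methylene and the quaternary C6. It is therefore the middle of the allyl radical C2–C1–C1′ that forms when a C4 radical adds to the CH2 end of a 2,3-disubstituted buta-1,3-diene; one event closes the six-membered ring, places the double bond and leaves no functional group behind.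
3. C6 also helps earlier: as a quaternary α-carbon it lets the C1 ketone enolise only towards C1′, which fixes the site of alkylation and of enol triflate formation, and its gem-dimethyl group favours ring closure.
4. Forward: geranyl bromide is arylated and oxidised at its (E)-methyl group to a C10 allylic bromide; α,α-dimethyl-γ-butyrolactone gives a silyloxy methyl ketone; enolate alkylation joins the two.
5. Enol triflate formation and Suzuki coupling give the diene, the silyl ether becomes the iodide, the radical cyclisation forms the only carbocycle made in the route, and oxidative demethylation followed by reduction frees the hydroquinone.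
6. Stereochemistry: there is no stereocentre. The C7′=C8′ (E) bond is bought with geranyl bromide, the C3′=C4′ (E) bond comes from the (E)-selective SeO2 oxidation, and neither is touched later; the geometry of the transient C1=C1′ bond is lost in the allyl radical.

Key step: step 11

Remark: in step 12 both quinone oxygens are taken to come from water (ipso attack, loss of methanol), as is accepted for the cerium oxidation of para-dimethoxyarenes.

**Route**

Step 1
Reactants: 1 1,4-dimethoxybenzene; 2 geranyl bromide [(2E)-1-bromo-3,7-dimethylocta-2,6-diene]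
Product: 4 2-[(2E)-3,7-dimethylocta-2,6-dien-1-yl]-1,4-dimethoxybenzene, via aryllithium 3 (not isolated)
Conditions: n-BuLi, TMEDA, Et2O, 0 °C to rt; then CuI (10 mol %), 2, THF, −78 °C to rt
Reagents that add atoms: none
Why: Directed ortho-lithiation of the dimethoxyarene followed by copper-catalysed SN2 alkylation of the aryllithium at the primary allylic carbon should give the linear product with the (E) double bond unchanged.

Step 2
Reactants: 4 2-[(2E)-3,7-dimethylocta-2,6-dien-1-yl]-1,4-dimethoxybenzene
Product: 5 (2E,6E)-8-(2,5-dimethoxyphenyl)-2,6-dimethylocta-2,6-dien-1-ol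
Conditions: SeO2 (10 mol %), salicylic acid (10 mol %), t-BuOOH, CH2Cl2, rt, stopped at partial conversion
Reagents that add atoms: tert-butyl hydroperoxide, CC(C)(C)OO (oxygen, passed on through catalytic selenium dioxide, O=[Se]=O)
Why: Riley-type allylic oxidation (ene reaction, then [2,3]-sigmatropic shift) should attack the more accessible terminal isopropylidene group at the methyl trans to the chain and so give the (E)-allylic alcohol.

Step 3
Reactants: 5 (2E,6E)-8-(2,5-dimethoxyphenyl)-2,6-dimethylocta-2,6-dien-1-ol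
Product: 6 2-[(2E,6E)-8-bromo-3,7-dimethylocta-2,6-dien-1-yl]-1,4-dimethoxybenzene
Conditions: CBr4, PPh3, CH2Cl2, 0 °C
Reagents that add atoms: carbon tetrabromide, BrC(Br)(Br)Br
Why: In the Appel reaction bromide displaces the alkoxyphosphonium group at the primary allylic carbon under neutral conditions, so the (E) double bond should neither migrate nor isomerise.

Step 4
Reactants: 7 α,α-dimethyl-γ-butyrolactone (3,3-dimethyloxolan-2-one)
Product: 8 5-hydroxy-3,3-dimethylpentan-2-one
Conditions: MeLi (1.05 equiv), Et2O, −78 °C; then H2O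
Reagents that add atoms: methyllithium, [Li]C
Why: Acyl substitution of a lactone by an organolithium: at −78 °C the hindered α,α-disubstituted lactone should take up one equivalent of methyllithium only, and hydrolysis gives the hydroxy methyl ketone.

Step 5
Reactants: 8 5-hydroxy-3,3-dimethylpentan-2-one
Product: 9 5-[(tert-butyldimethylsilyl)oxy]-3,3-dimethylpentan-2-one
Conditions: TBSCl, imidazole, DMF, rt
Reagents that add atoms: tert-butyldimethylsilyl chloride, CC(C)(C)[Si](C)(C)Cl
Why: Imidazole-assisted silylation of the primary hydroxyl group takes the alcohol out of the ring–chain equilibrium of the γ-hydroxy ketone and masks it against the bases of steps 6 and 7.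

Step 6
Reactants: 9 5-[(tert-butyldimethylsilyl)oxy]-3,3-dimethylpentan-2-one; 6 2-[(2E,6E)-8-bromo-3,7-dimethylocta-2,6-dien-1-yl]-1,4-dimethoxybenzene
Product: 11 (7E,11E)-1-[(tert-butyldimethylsilyl)oxy]-13-(2,5-dimethoxyphenyl)-3,3,7,11-tetramethyltrideca-7,11-dien-4-one, via lithium enolate 10 (not isolated)
Conditions: LiN(i-Pr)2, THF, −78 °C; then 6 (0.7 equiv), DMPU, −78 to −20 °C
Reagents that add atoms: none
Why: Kinetic lithium enolate alkylation: the quaternary C6 leaves the methyl group as the only enolisable position, the enolate displaces the primary allylic bromide by SN2 to form the C1′–C2′ bond with both (E) double bonds intact, and excess enolate suppresses double alkylation.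

Step 7
Reactants: 11 (7E,11E)-1-[(tert-butyldimethylsilyl)oxy]-13-(2,5-dimethoxyphenyl)-3,3,7,11-tetramethyltrideca-7,11-dien-4-one
Product: 13 (4Z,7E,11E)-1-[(tert-butyldimethylsilyl)oxy]-13-(2,5-dimethoxyphenyl)-3,3,7,11-tetramethyltrideca-4,7,11-trien-4-yl trifluoromethanesulfonate, via potassium enolate 12 (not isolated)
Conditions: KN(SiMe3)2, THF, −78 °C; then PhNTf2, −78 to 0 °C
Reagents that add atoms: N-phenylbis(trifluoromethanesulfonimide), O=S(=O)(N(c1ccccc1)S(=O)(=O)C(F)(F)F)C(F)(F)F
Why: Enolate O-triflation: deprotonation can occur only at C1′, the bulky tertiary alkyl group should favour the (Z)-enolate, and trapping with PhNTf2 gives the enol triflate (its geometry is without consequence later).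

Step 8
Reactants: 13 (4Z,7E,11E)-1-[(tert-butyldimethylsilyl)oxy]-13-(2,5-dimethoxyphenyl)-3,3,7,11-tetramethyltrideca-4,7,11-trien-4-yl trifluoromethanesulfonate; 14 isopropenylboronic acid pinacol ester
Product: 15 tert-butyl{[(4E,7E,11E)-13-(2,5-dimethoxyphenyl)-3,3,7,11-tetramethyl-4-(prop-1-en-2-yl)trideca-4,7,11-trien-1-yl]oxy}dimethylsilane
Conditions: Pd(PPh3)4 (5 mol %), K3PO4, 1,4-dioxane/H2O, 80 °C
Reagents that add atoms: none
Why: Suzuki–Miyaura coupling of an enol triflate with an alkenyl boronate (oxidative addition to zerovalent palladium, transmetalation, reductive elimination), a reaction type that tolerates a neighbouring quaternary carbon as in steroidal 17-enol triflates, should build the 2,3-disubstituted buta-1,3-diene with retention at C1=C1′.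

Step 9
Reactants: 15 tert-butyl{[(4E,7E,11E)-13-(2,5-dimethoxyphenyl)-3,3,7,11-tetramethyl-4-(prop-1-en-2-yl)trideca-4,7,11-trien-1-yl]oxy}dimethylsilane
Product: 16 (4E,7E,11E)-13-(2,5-dimethoxyphenyl)-3,3,7,11-tetramethyl-4-(prop-1-en-2-yl)trideca-4,7,11-trien-1-ol
Conditions: Bu4NF, THF, 0 °C to rt
Reagents that add atoms: none
Why: Fluoride cleavage of the primary silyl ether; the diene, the isolated alkenes and the aryl methyl ethers are inert to Bu4NF.

Step 10
Reactants: 16 (4E,7E,11E)-13-(2,5-dimethoxyphenyl)-3,3,7,11-tetramethyl-4-(prop-1-en-2-yl)trideca-4,7,11-trien-1-ol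
Product: 17 2-[(2E,6E,9E)-13-iodo-3,7,11,11-tetramethyl-10-(prop-1-en-2-yl)trideca-2,6,9-trien-1-yl]-1,4-dimethoxybenzene
Conditions: I2, PPh3, imidazole, CH2Cl2, 0 °C, dark
Reagents that add atoms: iodine, I-I
Why: Appel-type iodination of a primary alcohol (SN2 on the alkoxyphosphonium ion) runs under neutral conditions in which no free iodine remains to add to the diene.

Step 11
Reactants: 17 2-[(2E,6E,9E)-13-iodo-3,7,11,11-tetramethyl-10-(prop-1-en-2-yl)trideca-2,6,9-trien-1-yl]-1,4-dimethoxybenzene
Product: 18 2-[(2E,6E)-3,7-dimethyl-9-(2,6,6-trimethylcyclohex-1-en-1-yl)nona-2,6-dien-1-yl]-1,4-dimethoxybenzene (jaspaquinol dimethyl ether)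
Conditions: Bu3SnH (1.2 equiv, syringe pump), AIBN (10 mol %), benzene (0.01 M), 80 °C
Reagents that add atoms: none
Why: The tributyltin radical abstracts iodine from 17 to give the primary C4 radical, which adds to the unsubstituted CH2 terminus (future C3) of the diene; the resulting allyl radical C2–C1–C1′ then takes hydrogen from Bu3SnH at the exocyclic C1′, which leaves the C1=C2 bond tetrasubstituted inside the new ring. The closest known reaction type is the tin hydride mediated cyclisation of 5-substituted hex-5-enyl radicals and of haloalkyl 1,3-dienes. The six-membered ring closes in the 6-endo-trig mode: the 5-exo alternative would have to attack the methyl-bearing C2 next to the fully substituted C1 and would give an unstabilised primary radical, whereas the endo path gives an allyl radical and is helped by the gem-dimethyl group at C6. No stereocentre is formed, and the two (E) double bonds of the chain should stay untouched because a stabilised allyl radical adds only sluggishly to isolated trisubstituted alkenes. The step needs regioselective hydrogen transfer to the allyl radical: the ring terminus C2 is tertiary and hindered, C1′ is secondary, and hydrogen delivery at C1′ also gives the more substituted, more stable alkene. Slow addition of Bu3SnH keeps direct reduction of the primary radical slower than cyclisation.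

Step 12
Reactants: 18 2-[(2E,6E)-3,7-dimethyl-9-(2,6,6-trimethylcyclohex-1-en-1-yl)nona-2,6-dien-1-yl]-1,4-dimethoxybenzene
Product: 20 jaspaquinol, via benzoquinone 19 (not isolated)
Conditions: (NH4)2Ce(NO3)6, MeCN/H2O, 0 °C; then aq Na2S2O4, EtOAc, rt, under argon
Reagents that add atoms: water, O
Why: Oxidative demethylation of the para-dimethoxyarene by tetravalent cerium (two one-electron oxidations with attack of water at the ipso carbons) should give the quinone faster than the isolated alkenes are oxidised, and dithionite reduces it to the hydroquinone in the same flask.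

**Compound list**

1 | 1,4-dimethoxybenzene | COc1ccc(OC)cc1 | starting material
2 | geranyl bromide, (2E)-1-bromo-3,7-dimethylocta-2,6-diene | CC(C)=CCC/C(C)=C/CBr | starting material
3 | (2,5-dimethoxyphenyl)lithium | [Li]c1cc(OC)ccc1OC | intermediate
4 | 2-[(2E)-3,7-dimethylocta-2,6-dien-1-yl]-1,4-dimethoxybenzene | CC(C)=CCC/C(C)=C/Cc1cc(OC)ccc1OC | intermediate
5 | (2E,6E)-8-(2,5-dimethoxyphenyl)-2,6-dimethylocta-2,6-dien-1-ol | OC/C(C)=C/CC/C(C)=C/Cc1cc(OC)ccc1OC | intermediate
6 | 2-[(2E,6E)-8-bromo-3,7-dimethylocta-2,6-dien-1-yl]-1,4-dimethoxybenzene | BrC/C(C)=C/CC/C(C)=C/Cc1cc(OC)ccc1OC | intermediate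
7 | α,α-dimethyl-γ-butyrolactone (3,3-dimethyloxolan-2-one) | CC1(C)CCOC1=O | starting material
8 | 5-hydroxy-3,3-dimethylpentan-2-one | CC(=O)C(C)(C)CCO | intermediate
9 | 5-[(tert-butyldimethylsilyl)oxy]-3,3-dimethylpentan-2-one | CC(=O)C(C)(C)CCO[Si](C)(C)C(C)(C)C | intermediate
10 | lithium enolate of 9 (lithium 5-[(tert-butyldimethylsilyl)oxy]-3,3-dimethylpent-1-en-2-olate) | C=C(O[Li])C(C)(C)CCO[Si](C)(C)C(C)(C)C | intermediate
11 | (7E,11E)-1-[(tert-butyldimethylsilyl)oxy]-13-(2,5-dimethoxyphenyl)-3,3,7,11-tetramethyltrideca-7,11-dien-4-one | CC(C)(CCO[Si](C)(C)C(C)(C)C)C(=O)CC/C(C)=C/CC/C(C)=C/Cc1cc(OC)ccc1OC | intermediate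
12 | potassium (4Z)-enolate of 11 | CC(C)(CCO[Si](C)(C)C(C)(C)C)/C(O[K])=C/C/C(C)=C/CC/C(C)=C/Cc1cc(OC)ccc1OC | intermediate
13 | (4Z,7E,11E)-1-[(tert-butyldimethylsilyl)oxy]-13-(2,5-dimethoxyphenyl)-3,3,7,11-tetramethyltrideca-4,7,11-trien-4-yl trifluoromethanesulfonate | CC(C)(CCO[Si](C)(C)C(C)(C)C)/C(OS(=O)(=O)C(F)(F)F)=C/C/C(C)=C/CC/C(C)=C/Cc1cc(OC)ccc1OC | intermediate
14 | isopropenylboronic acid pinacol ester (4,4,5,5-tetramethyl-2-(prop-1-en-2-yl)-1,3,2-dioxaborolane) | CC(=C)B1OC(C)(C)C(C)(C)O1 | starting material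
15 | tert-butyl{[(4E,7E,11E)-13-(2,5-dimethoxyphenyl)-3,3,7,11-tetramethyl-4-(prop-1-en-2-yl)trideca-4,7,11-trien-1-yl]oxy}dimethylsilane | CC(C)(CCO[Si](C)(C)C(C)(C)C)/C(C(C)=C)=C/C/C(C)=C/CC/C(C)=C/Cc1cc(OC)ccc1OC | intermediate
16 | (4E,7E,11E)-13-(2,5-dimethoxyphenyl)-3,3,7,11-tetramethyl-4-(prop-1-en-2-yl)trideca-4,7,11-trien-1-ol | CC(C)(CCO)/C(C(C)=C)=C/C/C(C)=C/CC/C(C)=C/Cc1cc(OC)ccc1OC | intermediate
17 | 2-[(2E,6E,9E)-13-iodo-3,7,11,11-tetramethyl-10-(prop-1-en-2-yl)trideca-2,6,9-trien-1-yl]-1,4-dimethoxybenzene | CC(C)(CCI)/C(C(C)=C)=C/C/C(C)=C/CC/C(C)=C/Cc1cc(OC)ccc1OC | intermediate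
18 | 2-[(2E,6E)-3,7-dimethyl-9-(2,6,6-trimethylcyclohex-1-en-1-yl)nona-2,6-dien-1-yl]-1,4-dimethoxybenzene | CC1=C(CC/C(C)=C/CC/C(C)=C/Cc2cc(OC)ccc2OC)C(C)(C)CCC1 | intermediate
19 | 2-[(2E,6E)-3,7-dimethyl-9-(2,6,6-trimethylcyclohex-1-en-1-yl)nona-2,6-dien-1-yl]cyclohexa-2,5-diene-1,4-dione | CC1=C(CC/C(C)=C/CC/C(C)=C/CC2=CC(=O)C=CC2=O)C(C)(C)CCC1 | intermediate
20 | jaspaquinol, 2-[(2E,6E)-3,7-dimethyl-9-(2,6,6-trimethylcyclohex-1-en-1-yl)nona-2,6-dien-1-yl]benzene-1,4-diol | CC1=C(CC/C(C)=C/CC/C(C)=C/Cc2cc(O)ccc2O)C(C)(C)CCC1 | target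

**Summary**

Total step count: 12.
Longest linear sequence: 10 steps (steps 1–3 and 6–12, from 1,4-dimethoxybenzene and geranyl bromide); the lactone branch (steps 4 and 5) joins at step 6.

Steps most likely to fail:

Step 11. The primary radical may be reduced before it cyclises, or hydrogen may return to ring C2 of the allyl radical and leave an exocyclic double bond. The fallback sets out from 6 and comes back at 18; it buys the ring instead of closing it. Commercial β-cyclocitral (2,6,6-trimethylcyclohex-1-ene-1-carbaldehyde) is reduced with NaBH4 in MeOH to β-cyclogeraniol F1. PBr3 and pyridine in Et2O give β-cyclogeranyl bromide F2, and PhSO2Na in DMF gives β-cyclogeranyl phenyl sulfone F3. Its lithium derivative (n-BuLi, THF, −78 °C) is alkylated with bromide 6 to give the C1′ sulfone adduct F4 (racemic). Reductive desulfonylation with PdCl2(dppp) and LiBHEt3 in THF, with hydride delivery to the exocyclic end of the allyl system, should give 18.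

Step 2. Oxidation may also occur at the inner double bond or at the benzylic position, and over-oxidation to the enal may reduce the amount of 5. The fallback sets out from 4 and comes back at 5; it rebuilds the chain terminus by cleavage and olefination. NBS in THF/H2O at 0 °C should form the terminal bromohydrin F5, which K2CO3 in MeOH closes to the terminal epoxide F6. H5IO6 in THF/Et2O cleaves the epoxide to the aldehyde F7. Wittig reaction with Ph3P=C(CH3)CO2Et in CH2Cl2 should give the (E)-enoate F8, and i-Bu2AlH in CH2Cl2 at −78 °C reduces it to 5.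

Step 8. Oxidative addition at the triflate flanked by the quaternary carbon may be slow, so that hydrolysis back to the ketone or protodeboronation of 14 takes over. The fallback sets out from 11 and comes back at 15; it replaces cross-coupling by carbonyl addition and elimination. Isopropenylmagnesium bromide with anhydrous CeCl3 in THF at −78 °C adds to ketone 11 to give the tertiary allylic alcohol F9 (racemic). Dehydration with the Burgess reagent in benzene at 50 °C can only go towards C1′, because C6 carries no hydrogen, and should give 15.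

**Further compounds**

F1 | step 11 | β-cyclogeraniol, (2,6,6-trimethylcyclohex-1-en-1-yl)methanol | CC1=C(CO)C(C)(C)CCC1
F2 | step 11 | β-cyclogeranyl bromide, 2-(bromomethyl)-1,3,3-trimethylcyclohex-1-ene | CC1=C(CBr)C(C)(C)CCC1
F3 | step 11 | β-cyclogeranyl phenyl sulfone | CC1=C(CS(=O)(=O)c2ccccc2)C(C)(C)CCC1
F4 | step 11 | 2-[(2E,6E)-3,7-dimethyl-9-(phenylsulfonyl)-9-(2,6,6-trimethylcyclohex-1-en-1-yl)nona-2,6-dien-1-yl]-1,4-dimethoxybenzene (racemic) | CC1=C(C(C/C(C)=C/CC/C(C)=C/Cc2cc(OC)ccc2OC)S(=O)(=O)c2ccccc2)C(C)(C)CCC1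
F5 | step 2 | (6E)-3-bromo-8-(2,5-dimethoxyphenyl)-2,6-dimethyloct-6-en-2-ol (racemic) | CC(C)(O)C(Br)CC/C(C)=C/Cc1cc(OC)ccc1OC
F6 | step 2 | 2-[(2E)-5-(3,3-dimethyloxiran-2-yl)-3-methylpent-2-en-1-yl]-1,4-dimethoxybenzene (racemic) | CC1(C)OC1CC/C(C)=C/Cc1cc(OC)ccc1OC
F7 | step 2 | (4E)-6-(2,5-dimethoxyphenyl)-4-methylhex-4-enal | O=CCC/C(C)=C/Cc1cc(OC)ccc1OC
F8 | step 2 | ethyl (2E,6E)-8-(2,5-dimethoxyphenyl)-2,6-dimethylocta-2,6-dienoate | CCOC(=O)/C(C)=C/CC/C(C)=C/Cc1cc(OC)ccc1OC
F9 | step 8 | (7E,11E)-1-[(tert-butyldimethylsilyl)oxy]-13-(2,5-dimethoxyphenyl)-3,3,7,11-tetramethyl-4-(prop-1-en-2-yl)trideca-7,11-dien-4-ol (racemic) | CC(C)(CCO[Si](C)(C)C(C)(C)C)C(O)(C(C)=C)CC/C(C)=C/CC/C(C)=C/Cc1cc(OC)ccc1OC
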